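**Plan**
- Cuts: ring-A bond C1–C6 (ketyl–enoate closure); side-chain bond C2'–C3' (sp3–sp2 cross-coupling); exocyclic C3=C bond of the enal (C3 ketone → enol triflate → 2-(hydroxymethyl)diene → 1,4-hydrogenation); acyclic C2–C3 bond (aldol); C5'–C6' bond at the side-chain carbinol (alkenylzinc addition).
- Enabling feature: in ring A (C1–C6) the quaternary C1 (methyl, two-carbon arm) and the methyl carbinol C6 are directly bonded and fully substituted, with the C6 hydroxyl trans to the arm. That C1–C6 bond is the one a C6 ketone ketyl makes when it adds to the β-carbon (C1) of a β-methyl enoate.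
- Forward order: aldol builds the C2/C3 chain; olefination and Wacker oxidation give the keto enoate; SmI2 closes ring A (the only ring); the acetate arm becomes an iodide and is joined to the alkenyl iodide side chain; the C3 carbinol becomes the Z-enal; desilylation ends the route.
- Stereochemistry: C2 and C3 come from an Evans syn-aldol with the (R)-benzyloxazolidinone; C1 and C6 arise in the ring closure under control of C2/C3 (C3 later becomes sp2). C8' comes from (S)-citronellal and C5' from a ligand-controlled alkenylzinc addition. 3'E comes from carboalumination, 6'E from hydroboration, and the enal Z geometry from cis-1,4-addition of H2 to an s-cis diene.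

Key step: step 9

Remark: (S)-citronellal of high enantiomeric purity is taken as commercially available; ring A is numbered C1 (quaternary, methyl and arm), C2 (oxypropyl CH), C3, C4, C5, C6 (methyl carbinol), and ring descriptors in names follow this numbering.
Abbreviations: TBDPS = tert-butyldiphenylsilyl, TES = triethylsilyl, TBS = tert-butyldimethylsilyl, TMS = trimethylsilyl; SC = (3E,5S,6E,8S)-5-(TBS-oxy)-4,8,12-trimethyltrideca-3,6,11-trien-1-yl.

**Ring-A fragment**

Step 1
Reactants: 1 δ-valerolactone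
Product: 4 silyloxy acid 5-(TBDPS-oxy)pentanoic acid, via sodium 5-hydroxypentanoate 2 (not isolated), via bis-silylated hydroxy acid 3 (not isolated)
Conditions: NaOH, H2O/MeOH, rt, evaporate; t-BuPh2SiCl, imidazole, DMF, rt; 1 M NaOH, THF/MeOH, 0 °C; 1 M HCl to pH 4
Reagents that add atoms: sodium hydroxide [Na+].[OH-]; tert-butyl(chloro)diphenylsilane CC(C)(C)[Si](Cl)(c1ccccc1)c1ccccc1
Why: Saponification opens the lactone, both oxygens are silylated and the labile silyl ester is hydrolysed again while the primary silyl ether stays (standard hydroxy-acid protection).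

Step 2
Reactants: 4 silyloxy acid; 5 (R)-4-benzyloxazolidin-2-one
Product: 7 (R)-4-benzyl-3-[5-(TBDPS-oxy)pentanoyl]oxazolidin-2-one, via mixed pivalic anhydride 6 (not isolated)
Conditions: t-BuCOCl, Et3N, THF, −20 °C; then 5, LiCl, −20 °C → rt
Reagents that add atoms: none
Why: N-Acylation of the oxazolidinone through the mixed pivalic anhydride, which is attacked at its less hindered acyl carbon (standard imide formation).

Step 3
Reactants: 7 acyl oxazolidinone; 8 pent-4-enal
Product: 10 (R)-4-benzyl-3-[(2R,3S)-2-[3-(TBDPS-oxy)propyl]-3-hydroxyhept-6-enoyl]oxazolidin-2-one, via Z-dibutylboron enolate 9 (not isolated)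
Conditions: Bu2BOTf, i-Pr2NEt, CH2Cl2, 0 °C; 8, −78 → 0 °C; pH 7 buffer, MeOH, 30% H2O2, 0 °C
Reagents that add atoms: none
Why: Evans syn-aldol reaction: the Z-boron enolate reacts through a Zimmerman–Traxler chair on the face away from the benzyl group of the (R)-auxiliary, which sets the acyl C2 (R) and C3 (S), the future ring carbons C2 and C3.

Step 4
Reactants: 10 aldol adduct
Product: 11 (2R,3S)-2-[3-(TBDPS-oxy)propyl]-3-hydroxy-N-methoxy-N-methylhept-6-enamide
Conditions: MeNH(OMe)·HCl, AlMe3, CH2Cl2, −20 → 0 °C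
Reagents that add atoms: N,O-dimethylhydroxylamine hydrochloride CNOC.Cl
Why: Weinreb transamidation with the aluminium amide, assisted by the free β-hydroxyl, cleaves the exocyclic imide bond without retro-aldol cleavage and returns the auxiliary.

Step 5
Reactants: 11 hydroxy Weinreb amide
Product: 12 (2R,3S)-2-[3-(TBDPS-oxy)propyl]-N-methoxy-N-methyl-3-(TES-oxy)hept-6-enamide
Conditions: Et3SiCl, imidazole, DMF, 0 °C → rt
Reagents that add atoms: chlorotriethylsilane CC[Si](Cl)(CC)CC
Why: Silylation of the secondary alcohol as a triethylsilyl ether, chosen because it can later be removed in the presence of the TBS and TBDPS ethers.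

Step 6
Reactants: 12 silylated Weinreb amide
Product: 13 (3R,4S)-3-[3-(TBDPS-oxy)propyl]-4-(TES-oxy)oct-7-en-2-one
Conditions: MeMgBr, THF, 0 °C
Reagents that add atoms: methylmagnesium bromide C[Mg]Br
Why: Weinreb ketone synthesis: the chelated tetrahedral adduct stops at the ketone stage.

Step 7
Reactants: 13 methyl ketone; 14 triethyl phosphonoacetate
Product: 16 ethyl (2E,4S,5S)-4-[3-(TBDPS-oxy)propyl]-3-methyl-5-(TES-oxy)nona-2,8-dienoate, via sodium phosphonoacetate carbanion 15 (not isolated)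
Conditions: 14, NaH, THF, 0 °C; then 13, rt → 50 °C
Reagents that add atoms: none
Why: Horner–Wadsworth–Emmons olefination of the methyl ketone, in which the reversible addition places the ester trans to the branched C4 substituent and should give the E-enoate.

Step 8
Reactants: 16 dienoate
Product: 17 ethyl (2E,4S,5S)-4-[3-(TBDPS-oxy)propyl]-3-methyl-8-oxo-5-(TES-oxy)non-2-enoate
Conditions: PdCl2 (10 mol %), Cu(OAc)2 (20 mol %), O2 (1 atm), DMA/H2O 7:1, rt
Reagents that add atoms: water O
Why: Tsuji–Wacker oxidation: Markovnikov hydroxypalladation of the monosubstituted alkene gives the methyl ketone, the trisubstituted electron-poor enoate is inert and the acetate-buffered medium spares the silyl ethers.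

Step 9
Reactants: 17 keto enoate
Product: 18 ethyl 2-[(1S,2S,3S,6S)-2-[3-(TBDPS-oxy)propyl]-6-hydroxy-1,6-dimethyl-3-(TES-oxy)cyclohexyl]acetate
Conditions: SmI2 (2.5 equiv), HMPA, t-BuOH (2 equiv), THF, −78 → 0 °C
Reagents that add atoms: none
Why: SmI2 (divalent samarium, activated by HMPA) transfers one electron to the methyl ketone; the samarium-bound ketyl (future C6) adds to the enoate β-carbon (future C1), the α-ester radical is reduced by a second equivalent and the samarium enolate is protonated by t-BuOH. The closest known reaction is the SmI2-mediated reductive ketyl–olefin cyclization of keto enoates to 2-hydroxycycloalkylacetates. Ring A closes in the 6-exo-trig mode through a chair in which the C2 oxypropyl chain and the C3 silyloxy group, trans to each other from the syn-aldol, are both equatorial. C1 is controlled by C2: with the C2–H eclipsing the enoate double bond (least allylic strain) the ester-bearing alkene terminus is pseudo-equatorial and the ketyl tethered through C3 reaches the alkene face anti to the C2 chain, so the acetate arm should end trans to that chain with the methyl axial. C6 is controlled by the bulky HMPA-solvated O–Sm group, which takes the equatorial site anti to the electron-rich enoate, so the hydroxyl should end trans to the arm and the hydroxy ester cannot lactonize. The step needs ketyl addition to outrun simple reduction of the ketone and of the enoate and needs the trans,trans diastereomer; the ester-activated acceptor held six atoms away, the absence of other reducible groups and the two equatorial anchors at C2 and C3 secure this.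

Step 10
Reactants: 18 hydroxy ester
Product: 19 ethyl 2-[(1S,2S,3S,6S)-2-[3-(TBDPS-oxy)propyl]-1,6-dimethyl-3-(TES-oxy)-6-(TMS-oxy)cyclohexyl]acetate
Conditions: Me3SiOTf, 2,6-lutidine, CH2Cl2, −78 °C
Reagents that add atoms: trimethylsilyl triflate C[Si](C)(C)OS(=O)(=O)C(F)(F)F
Why: Silylation with the silyl triflate caps the hindered tertiary hydroxyl, which would otherwise close a tetrahydrofuran onto the arm once its terminus carries a leaving group.

Step 11
Reactants: 19 silylated ester
Product: 20 2-[(1S,2S,3S,6S)-2-[3-(TBDPS-oxy)propyl]-1,6-dimethyl-3-(TES-oxy)-6-(TMS-oxy)cyclohexyl]ethanol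
Conditions: i-Bu2AlH (2.5 equiv), CH2Cl2, −78 → 0 °C; Rochelle salt
Reagents that add atoms: none
Why: Hydride reduction of the ester to the primary alcohol with i-Bu2AlH, which leaves the silyl ethers untouched.

Step 12
Reactants: 20 primary alcohol
Product: 21 (1S,2S,3S,6S)-1-(2-iodoethyl)-2-[3-(TBDPS-oxy)propyl]-1,6-dimethyl-3-(TES-oxy)-6-(TMS-oxy)cyclohexane
Conditions: I2, PPh3, imidazole, CH2Cl2, 0 °C
Reagents that add atoms: iodine II
Why: Appel-type iodination (phosphonium activation of the primary alcohol, then SN2 displacement by iodide) under imidazole buffering.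

**Side-chain fragment**

Step 13
Reactants: 22 (S)-citronellal
Product: 24 (3S)-3,7-dimethyloct-6-en-1-yne, via alkenyl nonaflate 23 (not isolated)
Conditions: n-C4F9SO2F, P2-Et phosphazene base, DMF, −20 °C → rt
Reagents that add atoms: none
Why: One-pot enol nonaflate formation and base-induced elimination converts the enolisable aldehyde into the terminal alkyne with the same carbon count, and the stereocentre, β to the carbonyl, is not touched.

Step 14
Reactants: 25 prop-2-yn-1-ol
Product: 27 (E)-3-iodo-2-methylprop-2-en-1-ol, via alkenylalane 26 (not isolated)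
Conditions: AlMe3 (3 equiv), Cp2ZrCl2 (25 mol %), CH2Cl2, 0 °C → rt; then I2, THF, −30 °C
Reagents that add atoms: trimethylaluminium C[Al](C)C; iodine II
Why: Zirconium-catalysed syn-carboalumination (methylalumination) of the alkyne followed by iodinolysis with retention gives the E-iodoalkene with the methyl on the internal carbon.

Step 15
Reactants: 27 iodo allylic alcohol
Product: 28 (E)-3-iodo-2-methylprop-2-enal
Conditions: MnO2, CH2Cl2, rt
Reagents that add atoms: none
Why: MnO2 oxidation of the allylic alcohol to the enal, which does not touch the alkenyl iodide.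

Step 16
Reactants: 24 alkyne; 28 iodo enal
Product: 31 (1E,3S,4E,6S)-1-iodo-2,6,10-trimethylundeca-1,4,9-trien-3-ol, via alkenylborane 29 (not isolated), via alkenylzinc 30 (not isolated)
Conditions: (c-C6H11)2BH (from BH3·SMe2 and cyclohexene), toluene, 0 °C → rt; Me2Zn, −78 °C; (−)-MIB (3-exo-morpholinoisoborneol, 5 mol %); 28, −10 °C
Reagents that add atoms: none
Why: Syn-hydroboration of the terminal alkyne, boron-to-zinc transmetalation and amino-alcohol-catalysed enantioselective alkenylzinc addition, in which the (−)-MIB–zinc complex delivers the E-alkenyl group to the Si face of the aldehyde and should give the (S)-carbinol (the antipodal ligand is available if the sense proves opposite).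

Step 17
Reactants: 31 dienol
Product: 32 (1E,3S,4E,6S)-3-(TBS-oxy)-1-iodo-2,6,10-trimethylundeca-1,4,9-triene
Conditions: t-BuMe2SiCl, imidazole, DMF, rt
Reagents that add atoms: tert-butyl(chloro)dimethylsilane CC(C)(C)[Si](C)(C)Cl
Why: Silylation of the doubly allylic alcohol under basic conditions, which avoids ionisation of this acid-sensitive carbinol.

**Fragment union and enal construction**

Step 18
Reactants: 21 alkyl iodide; 32 alkenyl iodide
Product: 34 (1S,2S,3S,6S)-1-SC-2-[3-(TBDPS-oxy)propyl]-1,6-dimethyl-3-(TES-oxy)-6-(TMS-oxy)cyclohexane, via alkylzinc iodide 33 (not isolated)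
Conditions: Zn dust (BrCH2CH2Br, Me3SiCl activation), LiCl, THF, 40 °C; then 32, Pd(dppf)Cl2 (5 mol %), THF/NMP, rt → 40 °C
Reagents that add atoms: none
Why: Negishi sp3–sp2 cross-coupling: zinc inserts into the primary C–I bond and the alkylzinc iodide couples with the alkenyl iodide under palladium catalysis with retention of the E geometry, the silyl ethers being inert.

Step 19
Reactants: 34 tetrasilyl ether
Product: 35 (1S,2S,3S,6S)-1-SC-2-[3-(TBDPS-oxy)propyl]-1,6-dimethylcyclohexane-3,6-diol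
Conditions: HF·pyridine, pyridine, THF, 0 °C
Reagents that add atoms: none
Why: Buffered fluoride cleaves the TMS ether and the secondary TES ether faster than the secondary TBS and primary TBDPS ethers (graded silyl ether lability).

Step 20
Reactants: 35 diol
Product: 36 (1S,2S,6S)-6-hydroxy-1-SC-2-[3-(TBDPS-oxy)propyl]-1,6-dimethylcyclohexan-3-one
Conditions: Dess–Martin periodinane, pyridine, CH2Cl2, 0 °C → rt
Reagents that add atoms: none
Why: Dess–Martin oxidation of the secondary C3 alcohol under buffered conditions, in which the tertiary alcohol cannot be oxidised and C2 should not epimerise.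

Step 21
Reactants: 36 hydroxy ketone
Product: 38 (1S,2S,6S)-6-hydroxy-1-SC-2-[3-(TBDPS-oxy)propyl]-1,6-dimethylcyclohex-3-en-3-yl trifluoromethanesulfonate, via dipotassium enolate alkoxide 37 (not isolated)
Conditions: KN(SiMe3)2 (2.2 equiv), THF, −78 °C; N-(5-chloropyridin-2-yl)triflimide, −78 °C
Reagents that add atoms: N-(5-chloropyridin-2-yl)-N-(trifluoromethylsulfonyl)trifluoromethanesulfonamide FC(F)(F)S(=O)(=O)N(c1ccc(Cl)cn1)S(=O)(=O)C(F)(F)F
Why: Kinetic deprotonation at the unhindered C4 methylene (C2 is a hindered methine) and O-triflation of the enolate give the C3–C4 enol triflate, while the second equivalent of base holds the tertiary hydroxyl as its alkoxide.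

Step 22
Reactants: 25 prop-2-yn-1-ol
Product: 39 2-(tributylstannyl)prop-2-en-1-ol
Conditions: Bu3SnH, Mo(CO)3(CNtBu)3 (2 mol %), hydroquinone, THF, 55 °C
Reagents that add atoms: tributyltin hydride CCCC[SnH](CCCC)CCCC
Why: Molybdenum-catalysed hydrostannation of the terminal alkyne, which places tin on the internal carbon and gives the α-stannylated allyl alcohol.

Step 23
Reactants: 38 enol triflate; 39 vinylstannane
Product: 40 2-[(1S,2R,6S)-6-hydroxy-1-SC-2-[3-(TBDPS-oxy)propyl]-1,6-dimethylcyclohex-3-en-3-yl]prop-2-en-1-ol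
Conditions: Pd(PPh3)4 (10 mol %), CuCl, LiCl, DMSO, 60 °C
Reagents that add atoms: none
Why: Stille cross-coupling of the enol triflate with the 1-substituted vinylstannane, accelerated by CuCl/LiCl for hindered partners, gives the 2-(hydroxymethyl)-1,3-diene.

Step 24
Reactants: 40 dienol
Product: 41 (2Z)-2-[(1S,2R,6S)-6-hydroxy-1-SC-2-[3-(TBDPS-oxy)propyl]-1,6-dimethylcyclohexan-3-ylidene]propan-1-ol
Conditions: (naphthalene)Cr(CO)3 (20 mol %), H2 (70 atm), THF, 45 °C
Reagents that add atoms: none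
Why: Arene–Cr(CO)3-catalysed 1,4-hydrogenation: only the conjugated diene can bind in its s-cis form, hydrogen adds to C4 and to the terminal methylene, so the new methyl is cis to C4 and the hydroxymethyl cis to C2 (Z), while the isolated alkenes of the side chain should not be reduced.

Step 25
Reactants: 41 Z-allylic alcohol
Product: 42 (2Z)-2-[(1S,2R,6S)-6-hydroxy-1-SC-2-[3-(TBDPS-oxy)propyl]-1,6-dimethylcyclohexan-3-ylidene]propanal
Conditions: Dess–Martin periodinane, pyridine, CH2Cl2, 0 °C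
Reagents that add atoms: none
Why: Dess–Martin oxidation of the primary allylic alcohol to the enal under buffered conditions that should leave the Z geometry and the tertiary alcohol intact.

Step 26
Reactants: 42 bis-silyl enal
Product: 43 (2Z)-2-[(1S,2R,6S)-6-hydroxy-1-[(3E,5S,6E,8S)-5-hydroxy-4,8,12-trimethyltrideca-3,6,11-trien-1-yl]-2-(3-hydroxypropyl)-1,6-dimethylcyclohexan-3-ylidene]propanal (CNP0323596.2)
Conditions: Bu4NF, AcOH (1:1), THF, 0 °C → rt
Reagents that add atoms: none
Why: Fluoride-mediated cleavage of the two remaining silyl ethers, buffered with acetic acid so that the enal (epimerisable at C2 through its dienolate) and the doubly allylic alcohol survive.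

**Compound list**

1 | δ-valerolactone (oxan-2-one) | O=C1CCCCO1 | starting material
2 | sodium 5-hydroxypentanoate | [Na+].[O-]C(=O)CCCCO | intermediate
3 | tert-butyldiphenylsilyl 5-(tert-butyldiphenylsilyloxy)pentanoate | CC(C)(C)[Si](c1ccccc1)(c1ccccc1)OCCCCC(=O)O[Si](c1ccccc1)(c1ccccc1)C(C)(C)C | intermediate
4 | 5-(tert-butyldiphenylsilyloxy)pentanoic acid | OC(=O)CCCCO[Si](c1ccccc1)(c1ccccc1)C(C)(C)C | intermediate
5 | (R)-4-benzyloxazolidin-2-one | O=C1N[C@H](Cc2ccccc2)CO1 | starting material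
6 | 5-(tert-butyldiphenylsilyloxy)pentanoic pivalic anhydride | CC(C)(C)C(=O)OC(=O)CCCCO[Si](c1ccccc1)(c1ccccc1)C(C)(C)C | intermediate
7 | (R)-4-benzyl-3-[5-(tert-butyldiphenylsilyloxy)pentanoyl]oxazolidin-2-one | O=C1OC[C@@H](Cc2ccccc2)N1C(=O)CCCCO[Si](c1ccccc1)(c1ccccc1)C(C)(C)C | intermediate
8 | pent-4-enal | C=CCCC=O | starting material
9 | (Z)-dibutylboron enolate of 7 | CCCCB(CCCC)O/C(=C\CCCO[Si](c1ccccc1)(c1ccccc1)C(C)(C)C)N1[C@H](Cc2ccccc2)COC1=O | intermediate
10 | (R)-4-benzyl-3-[(2R,3S)-2-[3-(tert-butyldiphenylsilyloxy)propyl]-3-hydroxyhept-6-enoyl]oxazolidin-2-one | C=CCC[C@H](O)[C@@H](CCCO[Si](c1ccccc1)(c1ccccc1)C(C)(C)C)C(=O)N1[C@H](Cc2ccccc2)COC1=O | intermediate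
11 | (2R,3S)-2-[3-(tert-butyldiphenylsilyloxy)propyl]-3-hydroxy-N-methoxy-N-methylhept-6-enamide | C=CCC[C@H](O)[C@@H](CCCO[Si](c1ccccc1)(c1ccccc1)C(C)(C)C)C(=O)N(C)OC | intermediate
12 | (2R,3S)-2-[3-(tert-butyldiphenylsilyloxy)propyl]-N-methoxy-N-methyl-3-(triethylsilyloxy)hept-6-enamide | C=CCC[C@H](O[Si](CC)(CC)CC)[C@@H](CCCO[Si](c1ccccc1)(c1ccccc1)C(C)(C)C)C(=O)N(C)OC | intermediate
13 | (3R,4S)-3-[3-(tert-butyldiphenylsilyloxy)propyl]-4-(triethylsilyloxy)oct-7-en-2-one | C=CCC[C@H](O[Si](CC)(CC)CC)[C@@H](CCCO[Si](c1ccccc1)(c1ccccc1)C(C)(C)C)C(C)=O | intermediate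
14 | triethyl phosphonoacetate | CCOC(=O)CP(=O)(OCC)OCC | starting material
15 | sodium salt of the triethyl phosphonoacetate carbanion | [Na+].CCOC(=O)[CH-]P(=O)(OCC)OCC | intermediate
16 | ethyl (2E,4S,5S)-4-[3-(tert-butyldiphenylsilyloxy)propyl]-3-methyl-5-(triethylsilyloxy)nona-2,8-dienoate | C=CCC[C@H](O[Si](CC)(CC)CC)[C@@H](CCCO[Si](c1ccccc1)(c1ccccc1)C(C)(C)C)/C(C)=C/C(=O)OCC | intermediate
17 | ethyl (2E,4S,5S)-4-[3-(tert-butyldiphenylsilyloxy)propyl]-3-methyl-8-oxo-5-(triethylsilyloxy)non-2-enoate (key-step precursor) | CC(=O)CC[C@H](O[Si](CC)(CC)CC)[C@@H](CCCO[Si](c1ccccc1)(c1ccccc1)C(C)(C)C)/C(C)=C/C(=O)OCC | intermediate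
18 | ethyl 2-[(1S,2S,3S,6S)-2-[3-(tert-butyldiphenylsilyloxy)propyl]-6-hydroxy-1,6-dimethyl-3-(triethylsilyloxy)cyclohexyl]acetate (key-step product; OH trans to the acetate arm, arm trans to the C2 chain, C3 silyloxy trans to the C2 chain) | CCOC(=O)C[C@@]1(C)[C@H](CCCO[Si](c2ccccc2)(c2ccccc2)C(C)(C)C)[C@@H](O[Si](CC)(CC)CC)CC[C@]1(C)O | intermediate
19 | C6 trimethylsilyl ether of 18 | CCOC(=O)C[C@@]1(C)[C@H](CCCO[Si](c2ccccc2)(c2ccccc2)C(C)(C)C)[C@@H](O[Si](CC)(CC)CC)CC[C@]1(C)O[Si](C)(C)C | intermediate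
20 | 2-[(1S,2S,3S,6S)-2-[3-(tert-butyldiphenylsilyloxy)propyl]-1,6-dimethyl-3-(triethylsilyloxy)-6-(trimethylsilyloxy)cyclohexyl]ethanol | OCC[C@@]1(C)[C@H](CCCO[Si](c2ccccc2)(c2ccccc2)C(C)(C)C)[C@@H](O[Si](CC)(CC)CC)CC[C@]1(C)O[Si](C)(C)C | intermediate
21 | (1S,2S,3S,6S)-1-(2-iodoethyl)-2-[3-(tert-butyldiphenylsilyloxy)propyl]-1,6-dimethyl-3-(triethylsilyloxy)-6-(trimethylsilyloxy)cyclohexane | ICC[C@@]1(C)[C@H](CCCO[Si](c2ccccc2)(c2ccccc2)C(C)(C)C)[C@@H](O[Si](CC)(CC)CC)CC[C@]1(C)O[Si](C)(C)C | intermediate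
22 | (S)-citronellal [(3S)-3,7-dimethyloct-6-enal] | CC(C)=CCC[C@H](C)CC=O | starting material
23 | (3S)-3,7-dimethylocta-1,6-dien-1-yl nonafluorobutanesulfonate (E/Z mixture) | CC(C)=CCC[C@H](C)C=COS(=O)(=O)C(F)(F)C(F)(F)C(F)(F)C(F)(F)F | intermediate
24 | (3S)-3,7-dimethyloct-6-en-1-yne | CC(C)=CCC[C@H](C)C#C | intermediate
25 | prop-2-yn-1-ol | C#CCO | starting material
26 | dimethylaluminium (E)-3-(dimethylalumanyl)-2-methylprop-2-en-1-olate | C[Al](C)/C=C(\C)CO[Al](C)C | intermediate
27 | (E)-3-iodo-2-methylprop-2-en-1-ol | OC/C(C)=C/I | intermediate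
28 | (E)-3-iodo-2-methylprop-2-enal | O=C/C(C)=C/I | intermediate
29 | dicyclohexyl[(1E,3S)-3,7-dimethylocta-1,6-dien-1-yl]borane | CC(C)=CCC[C@H](C)/C=C/B(C1CCCCC1)C1CCCCC1 | intermediate
30 | [(1E,3S)-3,7-dimethylocta-1,6-dien-1-yl](methyl)zinc | CC(C)=CCC[C@H](C)/C=C/[Zn]C | intermediate
31 | (1E,3S,4E,6S)-1-iodo-2,6,10-trimethylundeca-1,4,9-trien-3-ol | CC(C)=CCC[C@H](C)/C=C/[C@H](O)/C(C)=C/I | intermediate
32 | (1E,3S,4E,6S)-3-(tert-butyldimethylsilyloxy)-1-iodo-2,6,10-trimethylundeca-1,4,9-triene | CC(C)=CCC[C@H](C)/C=C/[C@H](O[Si](C)(C)C(C)(C)C)/C(C)=C/I | intermediate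
33 | alkylzinc iodide from 21 (I–Zn on the arm terminus) | I[Zn]CC[C@@]1(C)[C@H](CCCO[Si](c2ccccc2)(c2ccccc2)C(C)(C)C)[C@@H](O[Si](CC)(CC)CC)CC[C@]1(C)O[Si](C)(C)C | intermediate
34 | (1S,2S,3S,6S)-1-SC-2-[3-(tert-butyldiphenylsilyloxy)propyl]-1,6-dimethyl-3-(triethylsilyloxy)-6-(trimethylsilyloxy)cyclohexane | CC(C)=CCC[C@H](C)/C=C/[C@H](O[Si](C)(C)C(C)(C)C)/C(C)=C/CC[C@@]1(C)[C@H](CCCO[Si](c2ccccc2)(c2ccccc2)C(C)(C)C)[C@@H](O[Si](CC)(CC)CC)CC[C@]1(C)O[Si](C)(C)C | intermediate
35 | (1S,2S,3S,6S)-1-SC-2-[3-(tert-butyldiphenylsilyloxy)propyl]-1,6-dimethylcyclohexane-3,6-diol | CC(C)=CCC[C@H](C)/C=C/[C@H](O[Si](C)(C)C(C)(C)C)/C(C)=C/CC[C@@]1(C)[C@H](CCCO[Si](c2ccccc2)(c2ccccc2)C(C)(C)C)[C@@H](O)CC[C@]1(C)O | intermediate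
36 | (1S,2S,6S)-6-hydroxy-1-SC-2-[3-(tert-butyldiphenylsilyloxy)propyl]-1,6-dimethylcyclohexan-3-one | CC(C)=CCC[C@H](C)/C=C/[C@H](O[Si](C)(C)C(C)(C)C)/C(C)=C/CC[C@@]1(C)[C@H](CCCO[Si](c2ccccc2)(c2ccccc2)C(C)(C)C)C(=O)CC[C@]1(C)O | intermediate
37 | dipotassium C3–C4 enolate C6 alkoxide of 36 | CC(C)=CCC[C@H](C)/C=C/[C@H](O[Si](C)(C)C(C)(C)C)/C(C)=C/CC[C@@]1(C)[C@H](CCCO[Si](c2ccccc2)(c2ccccc2)C(C)(C)C)C([O-])=CC[C@]1(C)[O-].[K+].[K+] | intermediate
38 | (1S,2S,6S)-6-hydroxy-1-SC-2-[3-(tert-butyldiphenylsilyloxy)propyl]-1,6-dimethylcyclohex-3-en-3-yl trifluoromethanesulfonate | CC(C)=CCC[C@H](C)/C=C/[C@H](O[Si](C)(C)C(C)(C)C)/C(C)=C/CC[C@@]1(C)[C@H](CCCO[Si](c2ccccc2)(c2ccccc2)C(C)(C)C)C(OS(=O)(=O)C(F)(F)F)=CC[C@]1(C)O | intermediate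
39 | 2-(tributylstannyl)prop-2-en-1-ol | C=C(CO)[Sn](CCCC)(CCCC)CCCC | intermediate
40 | 2-[(1S,2R,6S)-6-hydroxy-1-SC-2-[3-(tert-butyldiphenylsilyloxy)propyl]-1,6-dimethylcyclohex-3-en-3-yl]prop-2-en-1-ol | CC(C)=CCC[C@H](C)/C=C/[C@H](O[Si](C)(C)C(C)(C)C)/C(C)=C/CC[C@@]1(C)[C@H](CCCO[Si](c2ccccc2)(c2ccccc2)C(C)(C)C)C(C(=C)CO)=CC[C@]1(C)O | intermediate
41 | (2Z)-2-[(1S,2R,6S)-6-hydroxy-1-SC-2-[3-(tert-butyldiphenylsilyloxy)propyl]-1,6-dimethylcyclohexan-3-ylidene]propan-1-ol (hydroxymethyl cis to C2) | CC(C)=CCC[C@H](C)/C=C/[C@H](O[Si](C)(C)C(C)(C)C)/C(C)=C/CC[C@@]1(C)[C@H](CCCO[Si](c2ccccc2)(c2ccccc2)C(C)(C)C)/C(=C(/C)CO)CC[C@]1(C)O | intermediate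
42 | (2Z)-2-[(1S,2R,6S)-6-hydroxy-1-SC-2-[3-(tert-butyldiphenylsilyloxy)propyl]-1,6-dimethylcyclohexan-3-ylidene]propanal | CC(C)=CCC[C@H](C)/C=C/[C@H](O[Si](C)(C)C(C)(C)C)/C(C)=C/CC[C@@]1(C)[C@H](CCCO[Si](c2ccccc2)(c2ccccc2)C(C)(C)C)/C(=C(/C)C=O)CC[C@]1(C)O | intermediate
43 | (2Z)-2-[(1S,2R,6S)-6-hydroxy-1-[(3E,5S,6E,8S)-5-hydroxy-4,8,12-trimethyltrideca-3,6,11-trien-1-yl]-2-(3-hydroxypropyl)-1,6-dimethylcyclohexan-3-ylidene]propanal | CC(C)=CCC[C@H](C)/C=C/[C@H](O)/C(C)=C/CC[C@@]1(C)[C@H](CCCO)/C(=C(/C)C=O)CC[C@]1(C)O | target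

**Totals**

Total step count: 26.
Longest linear sequence: 20 steps (steps 1–12, 18–21, 23–26).

**Steps most likely to fail, with fallbacks**

Step 9 (key step). The ketone ketyl may add too slowly to the β,β-disubstituted enoate, so that simple reduction of the ketone competes, or the C6 oxygen may not settle cleanly trans to the arm. The fallback keeps the C1–C6 ketyl–enoate closure but sets C6 after the ring is formed; it sets out from 16. Oxidative cleavage of the terminal alkene (OsO4 cat., NaIO4, 2,6-lutidine, dioxane/H2O) would give the aldehyde ethyl (2E,4S,5S)-4-[3-(tert-butyldiphenylsilyloxy)propyl]-3-methyl-8-oxo-5-(triethylsilyloxy)oct-2-enoate F1. Its less hindered aldehyde ketyl should close ring A under the same SmI2 conditions to the secondary alcohol ethyl 2-[(1S,2S,3S,6S)-2-[3-(tert-butyldiphenylsilyloxy)propyl]-6-hydroxy-1-methyl-3-(triethylsilyloxy)cyclohexyl]acetate F2. Dess–Martin oxidation would erase the C6 configuration and give the cyclohexanone ethyl 2-[(1S,2S,3S)-2-[3-(tert-butyldiphenylsilyloxy)propyl]-1-methyl-6-oxo-3-(triethylsilyloxy)cyclohexyl]acetate F3. Excess AlMe3 in toluene, which delivers methyl to cyclohexanones from the axial direction and leaves the ester alone at low temperature, should then give the equatorial tertiary alcohol, and the route is rejoined at 18.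

Step 24. The hindered 2,3-disubstituted diene may not reach the s-cis chromium complex, so that the 1,4-hydrogenation stalls, or olefin migration in the skipped diene of the side chain may set in at the temperature needed. The fallback makes the enal by carbonyl olefination and sets out from ketone 36. Peterson formyl-olefination with lithiated N-cyclohexyl-2-(triethylsilyl)propan-1-imine (LiN(i-Pr)2, THF, −78 → 0 °C, one extra equivalent for the tertiary hydroxyl) would give the N-cyclohexyl imine of enal 42 F4 as a mixture of geometric isomers. Hydrolysis in AcOH/NaOAc buffer would release the enal; the Z isomer is separated, the E isomer is returned after photo-equilibration, and the route is rejoined at 42.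

Step 7. Olefination of the α-branched, β-silyloxy methyl ketone may be slow, so that enolisation epimerises the carbon next to the carbonyl or eliminates the silyloxy group before the phosphonate adds. The fallback builds the enoate stereospecifically and sets out from Weinreb amide 12. The lithium enolate of ethyl acetate (LiN(i-Pr)2, EtOAc, THF, −78 °C) would give the β-keto ester ethyl (4R,5S)-4-[3-(tert-butyldiphenylsilyloxy)propyl]-3-oxo-5-(triethylsilyloxy)non-8-enoate F5, whose doubly activated methylene takes up the base and shields the stereocentre. NaH and then PhNTf2 should give, through the chelated sodium enolate, the enol triflate ethyl (2Z,4R,5S)-4-[3-(tert-butyldiphenylsilyloxy)propyl]-5-(triethylsilyloxy)-3-(trifluoromethylsulfonyloxy)nona-2,8-dienoate F6. Iron-catalysed methylation with retention (MeMgBr, Fe(acac)3, THF/NMP, −30 °C) would give the E-enoate and rejoin the route at 16.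

**Further compounds**

F1 | step 9 | ethyl (2E,4S,5S)-4-[3-(tert-butyldiphenylsilyloxy)propyl]-3-methyl-8-oxo-5-(triethylsilyloxy)oct-2-enoate | O=CCC[C@H](O[Si](CC)(CC)CC)[C@@H](CCCO[Si](c1ccccc1)(c1ccccc1)C(C)(C)C)/C(C)=C/C(=O)OCC
F2 | step 9 | ethyl 2-[(1S,2S,3S,6S)-2-[3-(tert-butyldiphenylsilyloxy)propyl]-6-hydroxy-1-methyl-3-(triethylsilyloxy)cyclohexyl]acetate | CCOC(=O)C[C@@]1(C)[C@H](CCCO[Si](c2ccccc2)(c2ccccc2)C(C)(C)C)[C@@H](O[Si](CC)(CC)CC)CC[C@@H]1O
F3 | step 9 | ethyl 2-[(1S,2S,3S)-2-[3-(tert-butyldiphenylsilyloxy)propyl]-1-methyl-6-oxo-3-(triethylsilyloxy)cyclohexyl]acetate | CCOC(=O)C[C@@]1(C)[C@H](CCCO[Si](c2ccccc2)(c2ccccc2)C(C)(C)C)[C@@H](O[Si](CC)(CC)CC)CCC1=O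
F4 | step 24 | N-cyclohexyl imine of enal 42 (Z isomer drawn; formed as a mixture of geometric isomers) | CC(C)=CCC[C@H](C)/C=C/[C@H](O[Si](C)(C)C(C)(C)C)/C(C)=C/CC[C@@]1(C)[C@H](CCCO[Si](c2ccccc2)(c2ccccc2)C(C)(C)C)/C(=C(/C)C=NC2CCCCC2)CC[C@]1(C)O
F5 | step 7 | ethyl (4R,5S)-4-[3-(tert-butyldiphenylsilyloxy)propyl]-3-oxo-5-(triethylsilyloxy)non-8-enoate | C=CCC[C@H](O[Si](CC)(CC)CC)[C@@H](CCCO[Si](c1ccccc1)(c1ccccc1)C(C)(C)C)C(=O)CC(=O)OCC
F6 | step 7 | ethyl (2Z,4R,5S)-4-[3-(tert-butyldiphenylsilyloxy)propyl]-5-(triethylsilyloxy)-3-(trifluoromethylsulfonyloxy)nona-2,8-dienoate | C=CCC[C@H](O[Si](CC)(CC)CC)[C@@H](CCCO[Si](c1ccccc1)(c1ccccc1)C(C)(C)C)/C(OS(=O)(=O)C(F)(F)F)=C/C(=O)OCC
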